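The ring alkene C3=C4 (ring numbered from C1, the CH bearing carbinol C15; C4 carries CH2OH) is read as a masked triple bond, and the fourteen-membered ring is cut there. Ring-closing alkyne metathesis of an acyclic diyne with two methyl-capped alkynes forges C3≡C4 and the macrocycle in one operation and leaves the trisubstituted alkenes C7=C8 and C11=C12 and the prenyl group untouched. The feature exploited is the trans relation of C2 and C5 across C3=C4 together with the nearby C15 hydroxyl, which can later bridge to C4 through silicon so that H and the hydroxymethyl carbon add trans. The precursor is a TES-protected diyne holding both stereocentres, assembled from epoxynerol, vinylmagnesium bromide, propyne and a (Z)-alkenyl iodide.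

Key step: step 10

Remark: the atom labels C1–C15 defined above are used throughout, also for acyclic compounds; the target is taken as drawn (R at C1, R at C15), and the bromohydrin and epoxide of steps 6 and 7 are racemic at a centre that step 7 removes.

Step 1
Reactants: 1 nerol
Product: 2 (2S,3R)-2,3-epoxynerol
Conditions: Ti(OiPr)4 (cat.), L-(+)-diethyl tartrate, t-BuOOH, 4 Å MS, CH2Cl2, −20 °C
Reagents that add atoms: tert-butyl hydroperoxide, CC(C)(C)OO
Why: Sharpless asymmetric epoxidation touches only the allylic-alcohol alkene and, with the L-(+)-tartrate, should deliver oxygen to the face that gives the (2S,3R)-epoxide, whose fully substituted carbon becomes C15 (retained) and whose CH carbon becomes C1 (inverted in step 2).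

Step 2
Reactants: 2 (2S,3R)-2,3-epoxynerol; 3 vinylmagnesium bromide
Product: 4 (2R,3R)-2-ethenyl-3,7-dimethyloct-6-ene-1,3-diol
Conditions: 3 (4 equiv), CuI (20 mol%), THF, −40 → 0 °C; aq. NH4Cl
Reagents that add atoms: none
Why: Copper-catalysed Grignard opening of a 2,3-epoxy alcohol, in which the vinyl cuprate should attack the secondary epoxide carbon (the other is fully substituted) anti to oxygen, so that C1 is set by SN2 inversion while C15 keeps the epoxide configuration as the tertiary alcohol.

Step 3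
Reactants: 4 (2R,3R)-2-ethenyl-3,7-dimethyloct-6-ene-1,3-diol
Product: 6 (2R,3R)-2-ethenyl-3,7-dimethyl-3-[(triethylsilyl)oxy]oct-6-en-1-yl trifluoromethanesulfonate, via hydroxy triflate 5 (not isolated)
Conditions: Tf2O (1.05 equiv), 2,6-lutidine, CH2Cl2, −78 °C; then TESOTf, −78 → −20 °C
Reagents that add atoms: trifluoromethanesulfonic anhydride, O=S(=O)(OS(=O)(=O)C(F)(F)F)C(F)(F)F; triethylsilyl trifluoromethanesulfonate, CC[Si](CC)(CC)OS(=O)(=O)C(F)(F)F
Why: One-flask chemoselective O-sulfonylation and O-silylation, in which triflic anhydride at −78 °C should take only the primary hydroxyl and the silyl triflate then caps the tertiary hydroxyl, so that no alkoxide can close an oxetane in step 4.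

Step 4
Reactants: 6 (2R,3R)-2-ethenyl-3,7-dimethyl-3-[(triethylsilyl)oxy]oct-6-en-1-yl trifluoromethanesulfonate; 7 propyne
Product: 8 triethyl{[(6R,7S)-7-ethenyl-2,6-dimethylundec-2-en-9-yn-6-yl]oxy}silane
Conditions: 7, n-BuLi, THF, −78 °C; then 6, THF/DMPU, −78 → −20 °C
Reagents that add atoms: none
Why: SN2 alkylation of a lithium acetylide by a primary triflate installs the methyl-capped C2–C3≡C arm; the acetylide is a weak base, so displacement should outrun elimination, and the silyl ether and both alkenes are inert.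

Step 5
Reactants: 9 2-butyne; 10 geranyl bromide
Product: 11 (6E)-7,11-dimethyldodeca-6,10-dien-2-yne
Conditions: 9 (excess), n-BuLi, TMEDA, THF, −78 → 0 °C; then 10, −78 °C → rt
Reagents that add atoms: none
Why: Propargylic lithiation of 2-butyne and SN2 alkylation by the primary allylic bromide should give the 1,5-enyne with the E alkene of geranyl bromide (later C7=C8) unchanged.

Step 6
Reactants: 11 (6E)-7,11-dimethyldodeca-6,10-dien-2-yne
Product: 13 2,2-dimethyl-3-[(3E)-3-methylnon-3-en-7-yn-1-yl]oxirane (racemic), via bromohydrin 12 (not isolated)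
Conditions: NBS, THF/H2O, 0 °C; then K2CO3, MeOH, rt
Reagents that add atoms: water, O
Why: Bromohydrin formation in aqueous THF favours the terminal trisubstituted alkene of a polyprenyl chain (the alkyne is far less nucleophilic), and base then closes the epoxide by intramolecular Williamson-type substitution; the new centre is racemic and is erased in step 7.

Step 7
Reactants: 13 2,2-dimethyl-3-[(3E)-3-methylnon-3-en-7-yn-1-yl]oxirane
Product: 14 (4E)-4-methyldec-4-en-8-ynal
Conditions: H5IO6, THF/Et2O, 0 °C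
Reagents that add atoms: none
Why: Periodic acid hydrolyses the epoxide to the glycol and cleaves it (Malaprade reaction) to the aldehyde and acetone without touching the trisubstituted alkene or the alkyne.

Step 8
Reactants: 14 (4E)-4-methyldec-4-en-8-ynal
Product: 15 (2Z,6E)-2-iodo-6-methyldodeca-2,6-dien-10-yne
Conditions: EtPPh3I, n-BuLi, THF, rt; I2, −78 °C; NaN(SiMe3)2, −20 °C; then 14, −78 °C
Reagents that add atoms: ethyltriphenylphosphonium iodide, CC[P+](c1ccccc1)(c1ccccc1)c1ccccc1.[I-]; iodine, II
Why: Stork–Zhao-type Wittig olefination, in which the non-stabilised α-iodo ylide should add to the aldehyde under kinetic control to give the (Z)-2-iodoalkene (iodine cis to the chain), the geometry needed for C11=C12.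

Step 9
Reactants: 8 triethyl{[(6R,7S)-7-ethenyl-2,6-dimethylundec-2-en-9-yn-6-yl]oxy}silane; 15 (2Z,6E)-2-iodo-6-methyldodeca-2,6-dien-10-yne
Product: 17 triethyl{[(6E,10Z,14R,15R)-14-(but-2-yn-1-yl)-7,11,15,19-tetramethylicosa-6,10,18-trien-2-yn-15-yl]oxy}silane, via alkyl-9-BBN borane 16 (not isolated)
Conditions: 9-BBN dimer (1.2 equiv B–H), THF, 0 °C → rt; then 15, Pd(dppf)Cl2 (cat.), AsPh3, Cs2CO3, DMF/H2O, rt
Reagents that add atoms: none
Why: Anti-Markovnikov hydroboration of the monosubstituted alkene by 9-BBN (much faster than reaction with the internal alkyne or the trisubstituted alkene; the alkyne of 15 never meets B–H) followed by B-alkyl Suzuki–Miyaura coupling forms C12–C13 with retention of the iodide geometry and so fixes the Z alkene.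

Step 10
Reactants: 17 triethyl{[(6E,10Z,14R,15R)-14-(but-2-yn-1-yl)-7,11,15,19-tetramethylicosa-6,10,18-trien-2-yn-15-yl]oxy}silane
Product: 18 triethyl({(2R)-2-[(1R,7E,11Z)-8,12-dimethylcyclotetradeca-7,11-dien-3-yn-1-yl]-6-methylhept-5-en-2-yl}oxy)silane
Conditions: Mo(≡CC6H4OMe-4)(OSiPh3)3 (10 mol%), 5 Å MS, toluene (2 mM), 60 °C
Reagents that add atoms: none
Why: Ring-closing alkyne metathesis: the molybdenum alkylidyne adds across one propynyl terminus in a [2+2] fashion to a molybdacyclobutadiene, cycloreversion hands the metal to C3 or C4, and the same sequence on the second terminus joins C3 to C4 and expels 2-butyne. The closest known reaction type is macrocyclic ring-closing alkyne metathesis of diynes with molybdenum alkylidyne triarylsilanolate catalysts. The fourteen-membered carbocycle C1–C14 is closed end to end at the new C3≡C4 bond, a macrocyclisation run at high dilution for a ring large enough to hold a linear C–C≡C–C unit without strain. No stereocentre is created, and C1, C15 and both alkene geometries pass through unchanged. The catalyst must discriminate alkynes from alkenes, which it does because alkylidynes do not engage the trisubstituted alkenes C7=C8 and C11=C12 or the prenyl group, and cyclisation must win over oligomerisation, which dilution, the reversibility of the exchange and the trapping of 2-butyne in 5 Å molecular sieves should secure. The triethylsilyl ether keeps the tertiary hydroxyl from protonating off the silanolate ligands.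

Step 11
Reactants: 18 triethyl({(2R)-2-[(1R,7E,11Z)-8,12-dimethylcyclotetradeca-7,11-dien-3-yn-1-yl]-6-methylhept-5-en-2-yl}oxy)silane
Product: 19 (2R)-2-[(1R,7E,11Z)-8,12-dimethylcyclotetradeca-7,11-dien-3-yn-1-yl]-6-methylhept-5-en-2-ol
Conditions: Bu4NF, THF, rt
Reagents that add atoms: none
Why: Fluoride-mediated cleavage of the silyl ether frees the C15 hydroxyl needed as tether anchor; nothing else in the molecule is fluoride-sensitive.

Step 12
Reactants: 19 (2R)-2-[(1R,7E,11Z)-8,12-dimethylcyclotetradeca-7,11-dien-3-yn-1-yl]-6-methylhept-5-en-2-ol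
Product: 20 {[(2R)-2-[(1R,7E,11Z)-8,12-dimethylcyclotetradeca-7,11-dien-3-yn-1-yl]-6-methylhept-5-en-2-yl]oxy}dimethylsilane
Conditions: ClSiMe2H, Et3N, DMAP (cat.), CH2Cl2, 0 °C → rt
Reagents that add atoms: chlorodimethylsilane, C[SiH](C)Cl
Why: O-silylation of the tertiary alcohol by the small chlorosilane under amine base and DMAP catalysis installs the Si–H tether on the C15 oxygen.

Step 13
Reactants: 20 {[(2R)-2-[(1R,7E,11Z)-8,12-dimethylcyclotetradeca-7,11-dien-3-yn-1-yl]-6-methylhept-5-en-2-yl]oxy}dimethylsilane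
Product: 21 bridged (Z)-alkenylsiloxane (2,2-dimethyl-1-oxa-2-silacyclohept-3-ene ring O–SiMe2–C4=C3–C2–C1–C15 spanning C1 and C4 of the macrocycle; H at C3 trans to Si; 7E,11Z; both stereocentres unchanged)
Conditions: [Cp*Ru(MeCN)3]PF6 (5 mol%), CH2Cl2, 0 °C → rt
Reagents that add atoms: none
Why: Ruthenium-catalysed intramolecular trans-hydrosilylation of a bis-homopropargylic silyl ether in the endo-dig mode should place silicon on C4 within a seven-membered oxasilacycle, whose ring geometry forces Si cis to C2, while hydrogen adds trans at C3, which gives the ring alkene with C2 and C5 trans; the cationic catalyst does not hydrosilylate the trisubstituted alkenes.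

Step 14
Reactants: 21 bridged (Z)-alkenylsiloxane
Product: 23 (2R)-2-[(1R,3Z,7E,11Z)-4-iodo-8,12-dimethylcyclotetradeca-3,7,11-trien-1-yl]-6-methylhept-5-en-2-ol, via O-silylated iodide 22 (not isolated)
Conditions: NIS, 2,6-lutidine, (CF3)2CHOH, 0 °C; then Bu4NF, THF, 0 °C
Reagents that add atoms: N-iodosuccinimide, O=C1CCC(=O)N1I
Why: Iododesilylation (electrophilic ipso-substitution steered to C4 by the β-silyl effect) should proceed with retention and faster than iodination of the unactivated trisubstituted alkenes, the C15 oxygen staying silylated during this stage so that it cannot iodo-etherify onto the prenyl alkene, and fluoride then strips the silicon residue from oxygen.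

Step 15
Reactants: 23 (2R)-2-[(1R,3Z,7E,11Z)-4-iodo-8,12-dimethylcyclotetradeca-3,7,11-trien-1-yl]-6-methylhept-5-en-2-ol
Product: 24 methyl (1Z,4R,7Z,11E)-4-[(2R)-2-hydroxy-6-methylhept-5-en-2-yl]-7,11-dimethylcyclotetradeca-1,7,11-triene-1-carboxylate
Conditions: Pd(PPh3)4 (10 mol%), CO (1 atm), MeOH, Et3N, DMF, 60 °C
Reagents that add atoms: carbon monoxide, [C-]#[O+]; methanol, CO
Why: Palladium-catalysed methoxycarbonylation of the alkenyl iodide (oxidative addition to zerovalent palladium, CO insertion, methanolysis of the acylpalladium) keeps the alkene geometry, and methanol in excess should outcompete the hindered tertiary hydroxyl for the acyl group.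

Step 16
Reactants: 24 methyl (1Z,4R,7Z,11E)-4-[(2R)-2-hydroxy-6-methylhept-5-en-2-yl]-7,11-dimethylcyclotetradeca-1,7,11-triene-1-carboxylate
Product: 25 (2R)-2-[(1R,3Z,7E,11Z)-4-(hydroxymethyl)-8,12-dimethylcyclotetradeca-3,7,11-trien-1-yl]-6-methylhept-5-en-2-ol (target, CNP0389814.1)
Conditions: iBu2AlH (excess), CH2Cl2, −78 → 0 °C; aq. potassium sodium tartrate
Reagents that add atoms: none
Why: 1,2-Reduction of the α,β-unsaturated ester by the aluminium hydride gives the allylic alcohol at low temperature and leaves the isolated alkenes untouched, which completes the target.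

Compound list

1 | nerol, (2Z)-3,7-dimethylocta-2,6-dien-1-ol | CC(C)=CCC/C(C)=C\CO | starting material
2 | (2S,3R)-2,3-epoxynerol, [(2S,3R)-3-methyl-3-(4-methylpent-3-en-1-yl)oxiran-2-yl]methanol | CC(C)=CCC[C@@]1(C)O[C@H]1CO | intermediate
3 | vinylmagnesium bromide | C=C[Mg]Br | starting material
4 | (2R,3R)-2-ethenyl-3,7-dimethyloct-6-ene-1,3-diol | CC(C)=CCC[C@@](C)(O)[C@H](C=C)CO | intermediate
5 | (2R,3R)-2-ethenyl-3-hydroxy-3,7-dimethyloct-6-en-1-yl trifluoromethanesulfonate (hydroxy triflate, not isolated) | CC(C)=CCC[C@@](C)(O)[C@H](C=C)COS(=O)(=O)C(F)(F)F | intermediate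
6 | (2R,3R)-2-ethenyl-3,7-dimethyl-3-[(triethylsilyl)oxy]oct-6-en-1-yl trifluoromethanesulfonate | CC(C)=CCC[C@@](C)(O[Si](CC)(CC)CC)[C@H](C=C)COS(=O)(=O)C(F)(F)F | intermediate
7 | propyne | CC#C | starting material
8 | triethyl{[(6R,7S)-7-ethenyl-2,6-dimethylundec-2-en-9-yn-6-yl]oxy}silane | CC(C)=CCC[C@@](C)(O[Si](CC)(CC)CC)[C@H](C=C)CC#CC | intermediate
9 | 2-butyne | CC#CC | starting material
10 | geranyl bromide, (2E)-1-bromo-3,7-dimethylocta-2,6-diene | CC(C)=CCC/C(C)=C/CBr | starting material
11 | (6E)-7,11-dimethyldodeca-6,10-dien-2-yne | CC(C)=CCC/C(C)=C/CCC#CC | intermediate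
12 | (6E)-3-bromo-2,6-dimethyldodec-6-en-10-yn-2-ol (bromohydrin, racemic, not isolated) | CC(C)(O)C(Br)CC/C(C)=C/CCC#CC | intermediate
13 | 2,2-dimethyl-3-[(3E)-3-methylnon-3-en-7-yn-1-yl]oxirane (racemic) | CC1(C)OC1CC/C(C)=C/CCC#CC | intermediate
14 | (4E)-4-methyldec-4-en-8-ynal | O=CCC/C(C)=C/CCC#CC | intermediate
15 | (2Z,6E)-2-iodo-6-methyldodeca-2,6-dien-10-yne | C/C(I)=C/CC/C(C)=C/CCC#CC | intermediate
16 | 9-{(3R,4R)-3-(but-2-yn-1-yl)-4,8-dimethyl-4-[(triethylsilyl)oxy]non-7-en-1-yl}-9-borabicyclo[3.3.1]nonane (not isolated) | CC(C)=CCC[C@@](C)(O[Si](CC)(CC)CC)[C@H](CCB1C2CCCC1CCC2)CC#CC | intermediate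
17 | triethyl{[(6E,10Z,14R,15R)-14-(but-2-yn-1-yl)-7,11,15,19-tetramethylicosa-6,10,18-trien-2-yn-15-yl]oxy}silane (diyne, precursor of the key step) | CC(C)=CCC[C@@](C)(O[Si](CC)(CC)CC)[C@H](CC/C(C)=C\CC/C(C)=C/CCC#CC)CC#CC | intermediate
18 | triethyl({(2R)-2-[(1R,7E,11Z)-8,12-dimethylcyclotetradeca-7,11-dien-3-yn-1-yl]-6-methylhept-5-en-2-yl}oxy)silane (cycloalkyne, product of the key step) | CC(C)=CCC[C@@](C)(O[Si](CC)(CC)CC)[C@H]1CC#CCC/C=C(\C)CC/C=C(/C)CC1 | intermediate
19 | (2R)-2-[(1R,7E,11Z)-8,12-dimethylcyclotetradeca-7,11-dien-3-yn-1-yl]-6-methylhept-5-en-2-ol | CC(C)=CCC[C@@](C)(O)[C@H]1CC#CCC/C=C(\C)CC/C=C(/C)CC1 | intermediate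
20 | {[(2R)-2-[(1R,7E,11Z)-8,12-dimethylcyclotetradeca-7,11-dien-3-yn-1-yl]-6-methylhept-5-en-2-yl]oxy}dimethylsilane | CC(C)=CCC[C@@](C)(O[SiH](C)C)[C@H]1CC#CCC/C=C(\C)CC/C=C(/C)CC1 | intermediate
21 | bridged (Z)-alkenylsiloxane: O–SiMe2 bridge from the C15 oxygen to C4, Si cis to C2, H at C3 | CC(C)=CCC[C@@]1(C)O[Si](C)(C)/C2=C\C[C@H]1CC/C(C)=C\CC/C(C)=C/CC2 | intermediate
22 | {[(2R)-2-[(1R,3Z,7E,11Z)-4-iodo-8,12-dimethylcyclotetradeca-3,7,11-trien-1-yl]-6-methylhept-5-en-2-yl]oxy}(1,1,1,3,3,3-hexafluoropropan-2-yloxy)dimethylsilane (not isolated) | CC(C)=CCC[C@@](C)(O[Si](C)(C)OC(C(F)(F)F)C(F)(F)F)[C@H]1C/C=C(\I)CC/C=C(\C)CC/C=C(/C)CC1 | intermediate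
23 | (2R)-2-[(1R,3Z,7E,11Z)-4-iodo-8,12-dimethylcyclotetradeca-3,7,11-trien-1-yl]-6-methylhept-5-en-2-ol | CC(C)=CCC[C@@](C)(O)[C@H]1C/C=C(\I)CC/C=C(\C)CC/C=C(/C)CC1 | intermediate
24 | methyl (1Z,4R,7Z,11E)-4-[(2R)-2-hydroxy-6-methylhept-5-en-2-yl]-7,11-dimethylcyclotetradeca-1,7,11-triene-1-carboxylate | CC(C)=CCC[C@@](C)(O)[C@H]1C/C=C(\C(=O)OC)CC/C=C(\C)CC/C=C(/C)CC1 | intermediate
25 | (2R)-2-[(1R,3Z,7E,11Z)-4-(hydroxymethyl)-8,12-dimethylcyclotetradeca-3,7,11-trien-1-yl]-6-methylhept-5-en-2-ol | CC(C)=CCC[C@@](C)(O)[C@H]1C/C=C(\CO)CC/C=C(\C)CC/C=C(/C)CC1 | target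

Total step count: 16.
Longest linear sequence: 12 steps (steps 1–4 and 9–16 from nerol; the branch from geranyl bromide, steps 5–8 and 9–16, is equally long).

Steps most likely to fail

Step 10 (key step). Intermolecular metathesis may outrun ring closure and give cyclic dimers or oligomers, or the alkylidyne may be deactivated by traces of protic impurities before the second alkyne is engaged. The fallback sets out from 8 and 15 and comes back at 18 by reversing the order of the two unions. Alkyne cross-metathesis of 8 with an excess of 15 under the same molybdenum catalyst (alkenyl iodides are tolerated, 2-butyne is removed by the sieves) should give the acyclic iodo dienyne F1. Hydroboration of its vinyl group with 9-BBN gives the alkylborane F2, and an intramolecular B-alkyl Suzuki–Miyaura coupling at high dilution (Pd(dppf)Cl2, AsPh3, Cs2CO3) closes the ring at C12–C13 to give 18.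

Step 14. Electrophilic iodine may add to or cyclise onto the other trisubstituted alkenes, or the silane may be protonated off, instead of clean ipso-substitution at C4. The fallback sets out from 18, replaces steps 11–14 and comes back at 23. Ruthenium-catalysed trans-hydrostannation of the cycloalkyne (Bu3SnH, [Cp*Ru(MeCN)3]PF6, CH2Cl2) is not directed and must be expected to give both regioisomers. The C4-stannane F3 is separated and converted by tin–iodine exchange (I2, CH2Cl2, −78 °C), which is far faster than attack of iodine on the alkenes, into the alkenyl iodide F4. Bu4NF then removes the silyl ether to give 23.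

Step 8. The Z selectivity of the iodo-olefination may erode and the E isomer, which is hard to remove at any later stage, would be carried forward; the enolisable aldehyde may also be consumed unproductively. The fallback sets out from 13, replaces steps 2–4 and 7–9 and comes back at 17.
- Epoxide 13 is isomerised (Al(OiPr)3, toluene, reflux) to the allylic alcohol F5.
- KH and Bu3SnCH2I give the stannylmethyl ether F6.
- n-BuLi at −78 °C triggers the Wittig–Still [2,3]-rearrangement, which is reliably Z-selective for this substitution pattern, to the homoallylic alcohol F7.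
- CBr4 and PPh3 give the bromide F8.
- Its Grignard reagent F9 (Mg, THF), used in excess, opens epoxide 2 under CuI catalysis to the diol F10.
- One-flask triflation and silylation as in step 3 gives the silyl triflate F12 by way of the hydroxy triflate F11.
- Propynyllithium as in step 4 then gives 17.

Further compounds

F1 | step 10 | triethyl{[(6R,7S,13E,17Z)-7-ethenyl-18-iodo-2,6,14-trimethylnonadeca-2,13,17-trien-9-yn-6-yl]oxy}silane | CC(C)=CCC[C@@](C)(O[Si](CC)(CC)CC)[C@H](C=C)CC#CCC/C=C(\C)CC/C=C(/C)I
F2 | step 10 | B-alkyl-9-BBN derived from F1 by hydroboration of the vinyl group | CC(C)=CCC[C@@](C)(O[Si](CC)(CC)CC)[C@H](CCB1C2CCCC1CCC2)CC#CCC/C=C(\C)CC/C=C(/C)I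
F3 | step 14 | C4-tributylstannyl (3Z,7E,11Z)-cyclotetradecatriene triethylsilyl ether (tin cis to C2) | CC(C)=CCC[C@@](C)(O[Si](CC)(CC)CC)[C@H]1C/C=C(\[Sn](CCCC)(CCCC)CCCC)CC/C=C(\C)CC/C=C(/C)CC1
F4 | step 14 | triethylsilyl ether of iodide 23 | CC(C)=CCC[C@@](C)(O[Si](CC)(CC)CC)[C@H]1C/C=C(\I)CC/C=C(\C)CC/C=C(/C)CC1
F5 | step 8 | (6E)-2,6-dimethyldodeca-1,6-dien-10-yn-3-ol (racemic) | C=C(C)C(O)CC/C(C)=C/CCC#CC
F6 | step 8 | tributyl({[(6E)-2,6-dimethyldodeca-1,6-dien-10-yn-3-yl]oxy}methyl)stannane | C=C(C)C(OC[Sn](CCCC)(CCCC)CCCC)CC/C(C)=C/CCC#CC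
F7 | step 8 | (3Z,7E)-3,7-dimethyltrideca-3,7-dien-11-yn-1-ol | OCC/C(C)=C\CC/C(C)=C/CCC#CC
F8 | step 8 | (3Z,7E)-1-bromo-3,7-dimethyltrideca-3,7-dien-11-yne | BrCC/C(C)=C\CC/C(C)=C/CCC#CC
F9 | step 8 | [(3Z,7E)-3,7-dimethyltrideca-3,7-dien-11-yn-1-yl]magnesium bromide | Br[Mg]CC/C(C)=C\CC/C(C)=C/CCC#CC
F10 | step 8 | (2R,3R)-2-[(3Z,7E)-3,7-dimethyltrideca-3,7-dien-11-yn-1-yl]-3,7-dimethyloct-6-ene-1,3-diol | CC(C)=CCC[C@@](C)(O)[C@H](CC/C(C)=C\CC/C(C)=C/CCC#CC)CO
F11 | step 8 | primary triflate of F10 with free tertiary hydroxyl | CC(C)=CCC[C@@](C)(O)[C@H](CC/C(C)=C\CC/C(C)=C/CCC#CC)COS(=O)(=O)C(F)(F)F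
F12 | step 8 | primary triflate of F10 with triethylsilyl ether at the tertiary oxygen | CC(C)=CCC[C@@](C)(O[Si](CC)(CC)CC)[C@H](CC/C(C)=C\CC/C(C)=C/CCC#CC)COS(=O)(=O)C(F)(F)F
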